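**Retrosynthetic overview**
1. Ring A (carbocycle) is never built. As in the biosynthesis it enters as an aromatic C7 unit: arene 1 is raised to the quinone level (bisketal 2, monoketal 3), the stand-in for the CoQ-type quinone.
2. Ring B (lactone) is the only ring formed and is closed first. Geranyl acetate 4 → 5 → phosphate 6; 6 + CO + bromo ester 7 (as zinc reagent 8) → γ-keto ester 9; ketoreductase-like reduction gives 4-hydroxy ester 10, which lactonises to 11, then 12 and bromide 13.
3. C6–H and C5–C1' disconnection: ene-reductase-like asymmetric 1,4-hydride addition to 3 gives enol ether 14, which is C-prenylated by 13 to give 15.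
4. C4: carbonyl reduction and unmasking of C1 (16 → antroquinonol B 17), then acetyl transfer to the target 18.

Numbering used below: ring C1–C6 as in the target (C1 ketone, C4 acetoxy carbon, C5 side-chain carbon, C6 methyl carbon); side chain C1'–C12' counted from the ring.

Assumption: 1, 4 and 7 are purchased; the facial senses of the two chiral catalysts are assigned by analogy (isophorone for (S)-DTBM-SEGPHOS/CuH, 4-oxo esters for RuCl2[(R)-BINAP]), and the enantiomeric ligand is used if either sense proves opposite.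

**Route**

Step 1
Reactants: 1 2,3,4,5-tetramethoxytoluene (1,2,3,4-tetramethoxy-5-methylbenzene)
Product: 3 quinone monoketal 2,3,4,4-tetramethoxy-5-methylcyclohexa-2,5-dien-1-one, via hexamethoxy bisketal 2 (not isolated)
Conditions: Pt anode, steel cathode, undivided cell, 1% KOH in MeOH, 0 °C, constant current (2.2 F/mol); then 5% aq AcOH–acetone, 0 °C
Reagents that add atoms: methanol, CO; water, O
Why: Anodic bis-ipso-methoxylation of the para-dimethoxy pair (quinone bisketal synthesis) gives 2, and controlled acid hydrolysis opens only the ketal whose oxocarbenium ion is stabilised by the β-methyl group, so the surviving ketal sits next to the methyl-bearing carbon (regioselective monoketal hydrolysis).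

Step 2
Reactants: 4 geranyl acetate
Product: 5 (2E,6E)-8-hydroxy-3,7-dimethylocta-2,6-dien-1-yl acetate
Conditions: SeO2 (0.1 equiv), t-BuOOH (3 equiv), salicylic acid (0.1 equiv), CH2Cl2, 25 °C
Reagents that add atoms: tert-butyl hydroperoxide, CC(C)(C)OO
Why: Catalytic SeO2 allylic oxidation (ene reaction then [2,3]-sigmatropic shift) takes place at the distal, more electron-rich trisubstituted alkene and at its E methyl group, leaving the acetate-deactivated proximal alkene.

Step 3
Reactants: 5 (2E,6E)-8-hydroxy-3,7-dimethylocta-2,6-dien-1-yl acetate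
Product: 6 (2E,6E)-8-[(diethoxyphosphoryl)oxy]-3,7-dimethylocta-2,6-dien-1-yl acetate
Conditions: ClP(O)(OEt)2, pyridine, DMAP (cat.), CH2Cl2, 0 °C
Reagents that add atoms: diethyl chlorophosphate, CCOP(=O)(Cl)OCC
Why: O-phosphorylation of the primary allylic alcohol installs a leaving group that zerovalent palladium ionises much faster than the allylic acetate at C1'.

Step 4
Reactants: 6 (2E,6E)-8-[(diethoxyphosphoryl)oxy]-3,7-dimethylocta-2,6-dien-1-yl acetate; 7 methyl (S)-3-bromo-2-methylpropanoate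
Product: 9 methyl (2R,6E,10E)-12-acetoxy-2,6,10-trimethyl-4-oxododeca-6,10-dienoate, via zinc homoenolate 8 (not isolated)
Conditions: 7, Zn dust, LiCl, THF, 40 °C; then 6, Pd(PPh3)4 (5 mol %), CO (1 atm), THF–DMPU, 25 °C
Reagents that add atoms: carbon monoxide, [C-]#[O+]
Why: Palladium-catalysed carbonylative three-component coupling (acylative Negishi-type): the phosphate is ionised selectively to the syn π-allyl complex, CO inserts at its unsubstituted terminus C8', and the acyl palladium is captured by zinc homoenolate 8, so the E alkene and the C11' centre brought in by 7 (11'R) are retained.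

Step 5
Reactants: 9 methyl (2R,6E,10E)-12-acetoxy-2,6,10-trimethyl-4-oxododeca-6,10-dienoate
Product: 11 lactone acetate (2E,6E)-3,7-dimethyl-8-[(2S,4R)-4-methyl-5-oxooxolan-2-yl]octa-2,6-dien-1-yl acetate, via hydroxy ester 10 (not isolated)
Conditions: RuCl2[(R)-BINAP] (0.5 mol %), H2 (100 atm), MeOH, 30 °C; then PPTS (cat.), CH2Cl2, 25 °C
Reagents that add atoms: none
Why: Noyori ester-directed asymmetric hydrogenation of the 4-oxo ester sets C9' (S) under catalyst control while the unfunctionalised trisubstituted alkenes and the allylic acetate stay untouched, and the 4-hydroxy ester 10 then closes by acid-catalysed lactonisation, the same 4-hydroxy acid closure presumed in the biosynthesis, to the 3,5-trans lactone.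

Step 6
Reactants: 11 lactone acetate (2E,6E)-3,7-dimethyl-8-[(2S,4R)-4-methyl-5-oxooxolan-2-yl]octa-2,6-dien-1-yl acetate
Product: 12 (3R,5S)-5-[(2E,6E)-8-hydroxy-2,6-dimethylocta-2,6-dien-1-yl]-3-methyloxolan-2-one
Conditions: K2CO3 (0.2 equiv), MeOH, 0 °C
Reagents that add atoms: none
Why: Base-catalysed transesterification (methanolysis) removes the primary acetate at 0 °C, conditions under which the γ-lactone and its α-stereocentre are left alone.

Step 7
Reactants: 12 (3R,5S)-5-[(2E,6E)-8-hydroxy-2,6-dimethylocta-2,6-dien-1-yl]-3-methyloxolan-2-one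
Product: 13 allylic bromide (3R,5S)-5-[(2E,6E)-8-bromo-2,6-dimethylocta-2,6-dien-1-yl]-3-methyloxolan-2-one
Conditions: CBr4, PPh3, CH2Cl2, 0 °C
Reagents that add atoms: carbon tetrabromide, BrC(Br)(Br)Br
Why: Appel bromination replaces the primary allylic hydroxyl by SN2 without changing alkene geometry or touching the lactone.

Step 8
Reactants: 3 quinone monoketal 2,3,4,4-tetramethoxy-5-methylcyclohexa-2,5-dien-1-one; 13 allylic bromide (3R,5S)-5-[(2E,6E)-8-bromo-2,6-dimethylocta-2,6-dien-1-yl]-3-methyloxolan-2-one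
Product: 15 (5R,6R)-2,3,4,4-tetramethoxy-5-methyl-6-{(2E,6E)-3,7-dimethyl-8-[(2S,4R)-4-methyl-5-oxooxolan-2-yl]octa-2,6-dien-1-yl}cyclohex-2-en-1-one, via silyl enol ether 14 (not isolated)
Conditions: 3 (1.5 equiv), Cu(OAc)2·H2O (3 mol %), (S)-DTBM-SEGPHOS (3 mol %), HSiMe(OEt)2 (1.5 equiv), toluene, 0 °C; then 13 (1.0 equiv), Bu4N[Ph3SiF2] (1.6 equiv), CH2Cl2, 0 to 25 °C
Reagents that add atoms: none
Why: Proposed new method: ligated CuH should deliver hydride only to C6 of 3, the one β-carbon that is not deactivated as a vinylogous ester, on the face chosen by the bisphosphine to give silyl enol ether 14 with C6 R, and the fluoride-released enolate should then attack the primary allylic carbon of 13 by SN2 anti to the new C6 methyl so that C5 is set trans (R); the closest known reaction type is the asymmetric copper hydride 1,4-reduction of 3-methylcycloalkenones with one-pot fluoride-promoted alkylation of the silyl enol ether (tandem conjugate reduction–enolate alkylation).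

Step 9
Reactants: 15 (5R,6R)-2,3,4,4-tetramethoxy-5-methyl-6-{(2E,6E)-3,7-dimethyl-8-[(2S,4R)-4-methyl-5-oxooxolan-2-yl]octa-2,6-dien-1-yl}cyclohex-2-en-1-one
Product: 17 antroquinonol B (4R,5R,6R)-4-hydroxy-2,3-dimethoxy-6-methyl-5-{(2E,6E)-3,7-dimethyl-8-[(2S,4R)-4-methyl-5-oxooxolan-2-yl]octa-2,6-dien-1-yl}cyclohex-2-en-1-one, via hydroxy ketal 16 (not isolated)
Conditions: LiBH(s-Bu)3 (1.2 equiv), THF, −78 °C; then 1 M aq HCl, THF, 0 °C
Reagents that add atoms: water, O
Why: Diastereoselective ketone reduction in which the hindered borohydride approaches C4 of the trans-diequatorial half-chair from the equatorial side to give the axial alcohol cis to the C5 chain (4R) while the lactone is inert at −78 °C, followed by hydrolysis of the allylic dimethyl ketal to the C1 enone (ketal hydrolysis).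

Step 10
Reactants: 17 antroquinonol B
Product: 18 4-acetylantroquinonol B (1R,5R,6R)-2,3-dimethoxy-5-methyl-4-oxo-6-{(2E,6E)-3,7-dimethyl-8-[(2S,4R)-4-methyl-5-oxooxolan-2-yl]octa-2,6-dien-1-yl}cyclohex-2-en-1-yl acetate
Conditions: Ac2O, pyridine, DMAP (cat.), CH2Cl2, 0 to 25 °C
Reagents that add atoms: acetic anhydride, CC(=O)OC(C)=O
Why: DMAP-catalysed O-acylation of the secondary alcohol proceeds with retention at C4 and parallels the last acetyl transfer of the biosynthesis.

**Compound list**
1 | 2,3,4,5-tetramethoxytoluene (1,2,3,4-tetramethoxy-5-methylbenzene) | COc1cc(C)c(OC)c(OC)c1OC | starting material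
2 | 1,2,3,3,6,6-hexamethoxy-4-methylcyclohexa-1,4-diene (quinone bisketal) | COC1=C(OC)C(OC)(OC)C(C)=CC1(OC)OC | intermediate
3 | 2,3,4,4-tetramethoxy-5-methylcyclohexa-2,5-dien-1-one (quinone monoketal) | COC1=C(OC)C(OC)(OC)C(C)=CC1=O | intermediate
4 | geranyl acetate, (2E)-3,7-dimethylocta-2,6-dien-1-yl acetate | CC(=O)OC/C=C(\C)CCC=C(C)C | starting material
5 | (2E,6E)-8-hydroxy-3,7-dimethylocta-2,6-dien-1-yl acetate | CC(=O)OC/C=C(\C)CC/C=C(\C)CO | intermediate
6 | (2E,6E)-8-[(diethoxyphosphoryl)oxy]-3,7-dimethylocta-2,6-dien-1-yl acetate | CC(=O)OC/C=C(\C)CC/C=C(\C)COP(=O)(OCC)OCC | intermediate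
7 | methyl (S)-3-bromo-2-methylpropanoate | BrC[C@@H](C)C(=O)OC | starting material
8 | [(2S)-3-methoxy-2-methyl-3-oxopropyl]zinc bromide (zinc homoenolate) | Br[Zn]C[C@@H](C)C(=O)OC | intermediate
9 | methyl (2R,6E,10E)-12-acetoxy-2,6,10-trimethyl-4-oxododeca-6,10-dienoate | CC(=O)OC/C=C(\C)CC/C=C(\C)CC(=O)C[C@@H](C)C(=O)OC | intermediate
10 | methyl (2R,4S,6E,10E)-12-acetoxy-4-hydroxy-2,6,10-trimethyldodeca-6,10-dienoate | CC(=O)OC/C=C(\C)CC/C=C(\C)C[C@@H](O)C[C@@H](C)C(=O)OC | intermediate
11 | (2E,6E)-3,7-dimethyl-8-[(2S,4R)-4-methyl-5-oxooxolan-2-yl]octa-2,6-dien-1-yl acetate | CC(=O)OC/C=C(\C)CC/C=C(\C)C[C@@H]1C[C@@H](C)C(=O)O1 | intermediate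
12 | (3R,5S)-5-[(2E,6E)-8-hydroxy-2,6-dimethylocta-2,6-dien-1-yl]-3-methyloxolan-2-one | OC/C=C(\C)CC/C=C(\C)C[C@@H]1C[C@@H](C)C(=O)O1 | intermediate
13 | (3R,5S)-5-[(2E,6E)-8-bromo-2,6-dimethylocta-2,6-dien-1-yl]-3-methyloxolan-2-one | BrC/C=C(\C)CC/C=C(\C)C[C@@H]1C[C@@H](C)C(=O)O1 | intermediate
14 | diethoxy(methyl){[(3R)-4,4,5,6-tetramethoxy-3-methylcyclohexa-1,5-dien-1-yl]oxy}silane | COC1=C(OC)C(OC)(OC)[C@H](C)C=C1O[Si](C)(OCC)OCC | intermediate
15 | (5R,6R)-2,3,4,4-tetramethoxy-5-methyl-6-{(2E,6E)-3,7-dimethyl-8-[(2S,4R)-4-methyl-5-oxooxolan-2-yl]octa-2,6-dien-1-yl}cyclohex-2-en-1-one | COC1=C(OC)C(=O)[C@H](C/C=C(\C)CC/C=C(\C)C[C@@H]2C[C@@H](C)C(=O)O2)[C@@H](C)C1(OC)OC | intermediate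
16 | (3R,5S)-5-{(2E,6E)-8-[(1R,2R,6R)-2-hydroxy-3,4,5,5-tetramethoxy-6-methylcyclohex-3-en-1-yl]-2,6-dimethylocta-2,6-dien-1-yl}-3-methyloxolan-2-one (hydroxy ketal) | COC1=C(OC)[C@H](O)[C@H](C/C=C(\C)CC/C=C(\C)C[C@@H]2C[C@@H](C)C(=O)O2)[C@@H](C)C1(OC)OC | intermediate
17 | antroquinonol B, (4R,5R,6R)-4-hydroxy-2,3-dimethoxy-6-methyl-5-{(2E,6E)-3,7-dimethyl-8-[(2S,4R)-4-methyl-5-oxooxolan-2-yl]octa-2,6-dien-1-yl}cyclohex-2-en-1-one | COC1=C(OC)[C@H](O)[C@H](C/C=C(\C)CC/C=C(\C)C[C@@H]2C[C@@H](C)C(=O)O2)[C@@H](C)C1=O | intermediate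
18 | 4-acetylantroquinonol B, (1R,5R,6R)-2,3-dimethoxy-5-methyl-4-oxo-6-{(2E,6E)-3,7-dimethyl-8-[(2S,4R)-4-methyl-5-oxooxolan-2-yl]octa-2,6-dien-1-yl}cyclohex-2-en-1-yl acetate | COC1=C(OC)[C@H](OC(C)=O)[C@H](C/C=C(\C)CC/C=C(\C)C[C@@H]2C[C@@H](C)C(=O)O2)[C@@H](C)C1=O | target

**Step count and risks**

Total step count: 10. Longest linear sequence: 9 steps (4 to 18, steps 2 to 10); step 1 is the one-step side branch.

Step 8 is the most likely to fail, because neither the CuH reduction of a quinone monoketal nor the alkylation of its enolate by a precious allylic bromide has direct precedent. The fallback sets out from 13 and comes back at 15. The C6–CH3 bond is made in place of the C6–H bond: commercial 2,3,4-trimethoxyphenol is oxidised with PhI(OAc)2 in MeOH to the nor-methyl monoketal 2,3,4,4-tetramethoxycyclohexa-2,5-dien-1-one F1. Copper-catalysed asymmetric conjugate methylation (Me2Zn, Cu(OTf)2, chiral phosphoramidite ligand, toluene, −30 °C) gives the methylzinc (3R)-enolate F2, which is C-alkylated by 13 (DMPU, 0 °C) to give 15.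

Step 4 is the second risk: uncatalysed or CO-free allyl–zinc coupling and drift of the β,γ-alkene into conjugation can compete. The fallback sets out from 6 and comes back at 9. CO insertion and C–C coupling are separated: palladium-catalysed thiocarbonylation of 6 (Pd(OAc)2, PPh3, CO, EtSH) gives S-ethyl (3E,7E)-9-acetoxy-3,7-dimethylnona-3,7-dienethioate F3, and a Fukuyama coupling of F3 with zinc reagent 8 (PdCl2(PPh3)2, toluene, 25 °C) gives 9.

Step 5 is the third risk: the ruthenium catalyst may isomerise or reduce the β,γ-alkene, or give low selectivity at C9'. The fallback sets out from 9 and comes back at 12. Pig-liver esterase in pH 7 buffer cleaves both esters to (2R,6E,10E)-12-hydroxy-2,6,10-trimethyl-4-oxododeca-6,10-dienoic acid F4. Ipc2BH, in the enantiomeric form that gives the 4S carbinol, binds as the acyloxyborane and reduces the ketone intramolecularly to (2R,4S,6E,10E)-4,12-dihydroxy-2,6,10-trimethyldodeca-6,10-dienoic acid F5, which lactonises on acidification to 12, so step 6 is bypassed as well.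

**Further compounds**
F1 | step 8 | 2,3,4,4-tetramethoxycyclohexa-2,5-dien-1-one | COC1=C(OC)C(OC)(OC)C=CC1=O
F2 | step 8 | methylzinc (3R)-4,4,5,6-tetramethoxy-3-methylcyclohexa-1,5-dien-1-olate | COC1=C(OC)C(OC)(OC)[C@H](C)C=C1O[Zn]C
F3 | step 4 | S-ethyl (3E,7E)-9-acetoxy-3,7-dimethylnona-3,7-dienethioate | CC(=O)OC/C=C(\C)CC/C=C(\C)CC(=O)SCC
F4 | step 5 | (2R,6E,10E)-12-hydroxy-2,6,10-trimethyl-4-oxododeca-6,10-dienoic acid | OC/C=C(\C)CC/C=C(\C)CC(=O)C[C@@H](C)C(=O)O
F5 | step 5 | (2R,4S,6E,10E)-4,12-dihydroxy-2,6,10-trimethyldodeca-6,10-dienoic acid | OC/C=C(\C)CC/C=C(\C)C[C@@H](O)C[C@@H](C)C(=O)O
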